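**Retrosynthetic overview**

1. The target is taken back to a bicyclo[3.3.1]nonane-4,9-dione 2-methyl enol ether. The C3 aroyl group (vinyl lithiation/acylation), the (S)-4-hydroxygeranyl arm on C5 (Wittig, Brown allylation, cross-metathesis, grown from a CH2C(O)SEt arm) and the C1 and C7 prenyl groups (Wittig on CH2CHO arms) are added last.
2. Key disconnection: C7–C8 in ring B (C1, C9, C5, C6, C7, C8). C7, the prenylated CH, is γ to the carbonyls C2, C4 and C9, and C8 is the quaternary gem-dimethyl carbon, so no enolate can make this bond. It is made by hydrogen atom transfer to an isopropenyl group on C1 and 6-exo addition of the tertiary C8 radical to the β-carbon C7 of an enal arm on C5.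
3. Ring A (C1, C2, C3, C4, C5, C9) with both quaternary carbons comes from methyl 2,6-dimethoxybenzoate. Birch reductive alkylation makes C1; the ester becomes C(CH3)2OSiEt3 (masked isopropenyl and steric director); bis-allylic oxidation and mono-demethylation give a vinylogous acid that is resolved; two C5 alkylations anti to the director put the allyl (later enal) arm cis to the masked isopropenyl group.
4. Order of ring formation: ring A is carried from the arene; ring B is closed in the key step.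

Key step: step 13

Remark 1: C1–C9 are the locants of the bicyclo[3.3.1]nonane core of the target and are used for the monocyclic ring A compounds too; enols are written as one tautomer, and CIP letters change along the route only through priority changes.
Remark 2: the enantiomer of 11 that carries the C1 configuration of the target is (S)-12; which chromatographic fraction it is has to be assigned.
Remark 3: B-allyldiisopinocampheylborane with isopinocampheyl groups from (+)-α-pinene is taken to add to the Si face of an aldehyde, as it does with benzaldehyde.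

**Route**

Step 1
Reactants: 1 2-iodoethanol
Product: 2 (2-iodoethoxy)triisopropylsilane
Conditions: i-Pr3SiCl, imidazole, CH2Cl2, 0 °C to rt
Reagents that add atoms: chlorotriisopropylsilane CC(C)[Si](Cl)(C(C)C)C(C)C
Why: Standard silylation of a primary alcohol with a silyl chloride and imidazole; the bulky silyl ether is meant to last until step 14.

Step 2
Reactants: 3 methyl 2,6-dimethoxybenzoate; 2 (2-iodoethoxy)triisopropylsilane
Product: 5 methyl 2,6-dimethoxy-1-[2-(triisopropylsilyloxy)ethyl]cyclohexa-2,5-diene-1-carboxylate, via lithium ester enolate 4 (not isolated)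
Conditions: Li, NH3/THF, t-BuOH (1 equiv), −78 °C; isoprene; then 2, −78 to −33 °C
Reagents that add atoms: none
Why: Birch reductive alkylation: reduction of the 2-alkoxybenzoate with one equivalent of proton donor stops at the cross-conjugated ester enolate, which the primary iodide alkylates at the ipso carbon to give quaternary C1 (not yet a stereocenter, since the two enol ethers are equivalent).

Step 3
Reactants: 5 diene ester
Product: 8 1,5-dimethoxy-6-[2-(triethylsilyloxy)propan-2-yl]-6-[2-(triisopropylsilyloxy)ethyl]cyclohexa-1,4-diene, via methyl ketone 6 (not isolated), via lithium alkoxide 7 (not isolated)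
Conditions: MeLi (excess), THF, −78 to 0 °C; then Et3SiOTf, −78 to 0 °C
Reagents that add atoms: methyllithium [Li]C; triethylsilyl trifluoromethanesulfonate CC[Si](CC)(CC)OS(=O)(=O)C(F)(F)F
Why: Double addition of methyllithium to the ester (acyl substitution, then carbonyl addition) gives the tertiary alkoxide, which is O-silylated in the same flask; the C(CH3)2OSiEt3 group is both the masked isopropenyl group and the steric director for step 9.

Step 4
Reactants: 8 bis(enol ether) diene
Product: 9 3,5-dimethoxy-4-[2-(triethylsilyloxy)propan-2-yl]-4-[2-(triisopropylsilyloxy)ethyl]cyclohexa-2,5-dien-1-one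
Conditions: t-BuOOH, (C5H5NH)2Cr2O7 (20 mol %), Celite, PhH, rt
Reagents that add atoms: tert-butyl hydroperoxide CC(C)(C)OO
Why: Chromium-mediated allylic oxidation with t-BuOOH of the doubly allylic C4 methylene, the only ring CH2, gives the cross-conjugated 3,5-dimethoxydienone, a known conversion of methoxy-1,4-cyclohexadienes from Birch alkylation.

Step 5
Reactants: 9 symmetric dienone
Product: 11 racemic 3-hydroxy-5-methoxy-4-[2-(triethylsilyloxy)propan-2-yl]-4-[2-(triisopropylsilyloxy)ethyl]cyclohexa-2,5-dien-1-one, via lithium vinylogous carboxylate 10 (not isolated)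
Conditions: LiCl, DMF, 130 °C; then cold 0.5 M HCl
Reagents that add atoms: none
Why: Krapcho-type SN2 demethylation of one vinylogous methyl ester by chloride; the anionic vinylogous carboxylate is not dealkylated a second time, so the two enantiotopic methoxy groups are told apart and C1 becomes a stereocenter (racemic).

Step 6
Reactants: 11 racemic vinylogous acid
Product: 12 (S)-3-hydroxy-5-methoxy-4-[2-(triethylsilyloxy)propan-2-yl]-4-[2-(triisopropylsilyloxy)ethyl]cyclohexa-2,5-dien-1-one
Conditions: preparative SFC, amylose tris(3,5-dimethylphenylcarbamate) phase, CO2/i-PrOH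
Reagents that add atoms: none
Why: Resolution by chromatography on a chiral stationary phase; C1 is quaternary and cannot racemise, and the (S) fraction is to be identified by anomalous-dispersion crystallography of a derivative.

Step 7
Reactants: 12 (S)-vinylogous acid
Product: 13 (S)-2-allyl-3-hydroxy-5-methoxy-4-[2-(triethylsilyloxy)propan-2-yl]-4-[2-(triisopropylsilyloxy)ethyl]cyclohexa-2,5-dien-1-one
Conditions: Pd(PPh3)4 (5 mol %), allyl methyl carbonate (1.05 equiv), THF, rt
Reagents that add atoms: allyl methyl carbonate C=CCOC(=O)OC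
Why: Tsuji–Trost allylation: the methoxide released from the carbonate deprotonates the vinylogous acid and the soft 1,3-dione enolate is C-allylated at C5 by the π-allylpalladium complex; C5 remains an enol carbon, so no stereocenter forms here.

Step 8
Reactants: 14 bromoacetyl bromide; 15 ethanethiol
Product: 16 S-ethyl 2-bromoethanethioate
Conditions: pyridine, CH2Cl2, −10 °C
Reagents that add atoms: none
Why: Acyl substitution of the acyl bromide by the thiol; the acyl bromide is far more electrophilic than the alkyl bromide.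

Step 9
Reactants: 13 C5-allyl enol; 16 S-ethyl 2-bromoethanethioate
Product: 17 S-ethyl 2-{(1R,3S)-1-allyl-4-methoxy-2,6-dioxo-3-[2-(triethylsilyloxy)propan-2-yl]-3-[2-(triisopropylsilyloxy)ethyl]cyclohex-4-en-1-yl}ethanethioate (target numbering: C1 S; C5 R)
Conditions: K2CO3, NaI (cat.), acetone, 40 °C
Reagents that add atoms: none
Why: SN2 C-alkylation of a 2-substituted cyclic 1,3-dione enolate by an α-halo carbonyl electrophile; allylic strain with the flanking C9–O and C2–OMe groups holds the bulky C(CH3)2OSiEt3 group axial over one face of the nearly planar enolate, so the electrophile enters from the other face and the allyl group is left cis to the masked isopropenyl group, which sets C5.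

Step 10
Reactants: 17 allyl thioester
Product: 18 S-ethyl 2-{(1R,3S)-4-methoxy-2,6-dioxo-1-[(E)-4-oxobut-2-en-1-yl]-3-[2-(triethylsilyloxy)propan-2-yl]-3-[2-(triisopropylsilyloxy)ethyl]cyclohex-4-en-1-yl}ethanethioate
Conditions: (H2IMes)(PCy3)Cl2Ru=CHPh (second-generation Grubbs catalyst, 5 mol %), crotonaldehyde (5 equiv), CH2Cl2, 40 °C
Reagents that add atoms: (E)-crotonaldehyde C/C=C/C=O
Why: Olefin cross-metathesis of the terminal allyl group with excess crotonaldehyde gives the (E)-enal; the vinylogous ester alkene is inert, and with the isopropenyl group still masked no ring-closing metathesis between the C1 and C5 arms is possible.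

Step 11
Reactants: 18 enal
Product: 19 S-ethyl 2-{(1R,3R)-3-(2-hydroxypropan-2-yl)-4-methoxy-2,6-dioxo-1-[(E)-4-oxobut-2-en-1-yl]-3-[2-(triisopropylsilyloxy)ethyl]cyclohex-4-en-1-yl}ethanethioate
Conditions: HF·pyridine, pyridine, THF, 0 °C
Reagents that add atoms: none
Why: Selective desilylation: acidic fluoride cleaves the tertiary triethylsilyl ether much faster than the primary triisopropylsilyl ether, and the non-basic medium avoids retro-aldol loss of acetone from the β-hydroxy ketone.

Step 12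
Reactants: 19 tertiary alcohol
Product: 20 S-ethyl 2-{(1R,3R)-4-methoxy-2,6-dioxo-1-[(E)-4-oxobut-2-en-1-yl]-3-(prop-1-en-2-yl)-3-[2-(triisopropylsilyloxy)ethyl]cyclohex-4-en-1-yl}ethanethioate (target numbering: C1 R; C5 R; isopropenyl cis to the enal arm)
Conditions: Burgess reagent (MeO2CN−SO2N+Et3), PhMe, 60 °C
Reagents that add atoms: none
Why: Burgess dehydration (syn-elimination through the sulfamate) of the tertiary alcohol under neutral conditions; C1 is quaternary, so only the isopropenyl alkene can form.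

Step 13
Reactants: 20 ring A isopropenyl enal
Product: 21 S-ethyl 2-{(1R,5R,7S)-2-methoxy-8,8-dimethyl-4,9-dioxo-7-(2-oxoethyl)-1-[2-(triisopropylsilyloxy)ethyl]bicyclo[3.3.1]non-2-en-5-yl}ethanethioate
Conditions: Fe(acac)3 (0.3 equiv), PhSiH3 (2.5 equiv), EtOH/HOCH2CH2OH (5:1), 60 °C, degassed
Reagents that add atoms: none
Why: An iron hydride formed from Fe(acac)3 and PhSiH3 transfers a hydrogen atom to the unhindered CH2 terminus of the C1 isopropenyl group, giving the tertiary radical C8, which adds to the enal β-carbon C7; the α-formyl radical is then reduced to the iron enolate and protonated by ethanol. The closest known reaction type is the hydrogen-atom-transfer reductive olefin coupling (radical conjugate addition, Giese reaction) of 1,1-disubstituted alkenes with enals and enones, in its intramolecular form. Ring B (C1, C9, C5, C6, C7, C8) closes in 6-exo-trig mode through a chair in which the C1 and C5 arms are 1,3-diaxial on a sofa-shaped ring A. The new stereocenter C7 is set by this chair: the CH=CH–CHO residue sits equatorial, away from the C2–C3–C4 bridge, so the CH2CHO group ends up exo. The step needs hydrogen atom transfer only at the isopropenyl group and cyclisation faster than reduction or 1,2-acyl shift of the β-keto radical; the first is secured because the other π-systems are electron-poor (enal, vinylogous ester) and the other arms are saturated (thioester, silyl ether), the second by the polarity match of nucleophilic radical and electrophilic acceptor and by the cis arrangement fixed in step 9.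

Step 14
Reactants: 21 bicyclic aldehyde
Product: 22 S-ethyl 2-[(1R,5R,7S)-1-(2-hydroxyethyl)-2-methoxy-8,8-dimethyl-4,9-dioxo-7-(2-oxoethyl)bicyclo[3.3.1]non-2-en-5-yl]ethanethioate
Conditions: HF·pyridine, THF, rt
Reagents that add atoms: none
Why: Fluoride cleavage of the primary silyl ether; aldehyde, thioester and vinylogous ester are stable to HF·pyridine.

Step 15
Reactants: 22 hydroxy aldehyde
Product: 23 S-ethyl 2-[(1R,5R,7S)-2-methoxy-8,8-dimethyl-4,9-dioxo-1,7-bis(2-oxoethyl)bicyclo[3.3.1]non-2-en-5-yl]ethanethioate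
Conditions: Dess–Martin periodinane, CH2Cl2, rt
Reagents that add atoms: none
Why: Dess–Martin oxidation of the primary alcohol to the aldehyde under neutral conditions.

Step 16
Reactants: 23 dialdehyde
Product: 24 S-ethyl 2-[(1R,5R,7R)-2-methoxy-8,8-dimethyl-1,7-bis(3-methylbut-2-en-1-yl)-4,9-dioxobicyclo[3.3.1]non-2-en-5-yl]ethanethioate
Conditions: i-PrPPh3 I, n-BuLi, THF, 0 °C; then 23, −78 to −20 °C
Reagents that add atoms: isopropyltriphenylphosphonium iodide CC(C)[P+](c1ccccc1)(c1ccccc1)c1ccccc1.[I-]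
Why: Wittig olefination of both aldehydes with the non-stabilised isopropylidene ylide at low temperature, where addition to aldehydes is much faster than acylation by the thioester or attack on the hindered ketones.

Step 17
Reactants: 24 bis-prenyl thioester
Product: 25 2-[(1R,5R,7R)-2-methoxy-8,8-dimethyl-1,7-bis(3-methylbut-2-en-1-yl)-4,9-dioxobicyclo[3.3.1]non-2-en-5-yl]acetaldehyde
Conditions: Et3SiH, Pd/C (10 mol %), acetone, rt
Reagents that add atoms: none
Why: Fukuyama reduction: palladium-catalysed reduction of the thioester by the silane stops at the aldehyde and should leave the ketones, the vinylogous ester and the trisubstituted alkenes untouched.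

Step 18
Reactants: 25 aldehyde
Product: 26 (E)-4-[(1R,5S,7R)-2-methoxy-8,8-dimethyl-1,7-bis(3-methylbut-2-en-1-yl)-4,9-dioxobicyclo[3.3.1]non-2-en-5-yl]-2-methylbut-2-enal
Conditions: Ph3P=C(CH3)CHO, PhMe, 80 °C
Reagents that add atoms: 2-(triphenylphosphoranylidene)propanal CC(C=O)=P(c1ccccc1)(c1ccccc1)c1ccccc1
Why: Wittig reaction with the formyl-stabilised ylide gives the (E)-2-methyl enal (thermodynamic E-selectivity of stabilised ylides).

Step 19
Reactants: 26 enal
Product: 28 (1R,5S,7R)-5-[(2E,4S)-4-hydroxy-3-methylhepta-2,6-dien-1-yl]-2-methoxy-8,8-dimethyl-1,7-bis(3-methylbut-2-en-1-yl)bicyclo[3.3.1]non-2-ene-4,9-dione, via borinate ester 27 (not isolated)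
Conditions: B-allyldiisopinocampheylborane (from (+)-α-pinene), Et2O, −78 °C; then NaBO3·4H2O, THF/H2O, rt
Reagents that add atoms: B-allyldiisopinocampheylborane (isopinocampheyl groups from (+)-α-pinene) C=CCB([C@@H]1C[C@@H]2C[C@H]([C@H]1C)C2(C)C)[C@@H]1C[C@@H]2C[C@H]([C@H]1C)C2(C)C
Why: Brown allylation: the chair transition state of this reagent delivers allyl to the Si face of the aldehyde (reagent control, remote from the core), which gives the (S)-carbinol; the ketones do not react at −78 °C.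

Step 20
Reactants: 28 homoallylic alcohol
Product: 29 (1R,5S,7R)-5-[(2E,4S)-4-hydroxy-3,7-dimethylocta-2,6-dien-1-yl]-2-methoxy-8,8-dimethyl-1,7-bis(3-methylbut-2-en-1-yl)bicyclo[3.3.1]non-2-ene-4,9-dione
Conditions: (H2IMes)(PCy3)Cl2Ru=CHPh (second-generation Grubbs catalyst, 5 mol %), 2-methylbut-2-ene/CH2Cl2, 40 °C
Reagents that add atoms: 2-methylbut-2-ene CC=C(C)C
Why: Cross-metathesis of the terminal alkene with 2-methylbut-2-ene turns allyl into prenyl; the trisubstituted alkenes already present are inert or react degenerately.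

Step 21
Reactants: 29 allylic alcohol
Product: 30 (1R,5S,7R)-5-[(2E,4S)-3,7-dimethyl-4-(triethylsilyloxy)octa-2,6-dien-1-yl]-2-methoxy-8,8-dimethyl-1,7-bis(3-methylbut-2-en-1-yl)bicyclo[3.3.1]non-2-ene-4,9-dione
Conditions: Et3SiOTf, 2,6-lutidine, CH2Cl2, −78 °C
Reagents that add atoms: triethylsilyl trifluoromethanesulfonate CC[Si](CC)(CC)OS(=O)(=O)C(F)(F)F
Why: Silylation of the secondary alcohol, so that no OH consumes base or acyl chloride in step 24.

Step 22
Reactants: 31 3,4-dihydroxybenzoic acid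
Product: 32 tert-butyldimethylsilyl 3,4-bis(tert-butyldimethylsilyloxy)benzoate
Conditions: t-BuMe2SiCl (3.3 equiv), imidazole, DMF, rt
Reagents that add atoms: tert-butylchlorodimethylsilane CC(C)(C)[Si](C)(C)Cl
Why: Exhaustive silylation of both phenols and the acid with a silyl chloride and imidazole.

Step 23
Reactants: 32 tris-silyl compound
Product: 33 3,4-bis(tert-butyldimethylsilyloxy)benzoyl chloride
Conditions: (COCl)2, DMF (cat.), CH2Cl2, 0 °C to rt
Reagents that add atoms: oxalyl chloride O=C(Cl)C(=O)Cl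
Why: Silyl esters are converted directly into acid chlorides by oxalyl chloride with catalytic DMF (Vilsmeier-type activation) under neutral conditions that leave aryl silyl ethers intact.

Step 24
Reactants: 30 silyl-protected bicycle; 33 aroyl chloride
Product: 35 (1R,5R,7R)-3-[3,4-bis(tert-butyldimethylsilyloxy)benzoyl]-5-[(2E,4S)-3,7-dimethyl-4-(triethylsilyloxy)octa-2,6-dien-1-yl]-2-methoxy-8,8-dimethyl-1,7-bis(3-methylbut-2-en-1-yl)bicyclo[3.3.1]non-2-ene-4,9-dione, via C3 vinyllithium 34 (not isolated)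
Conditions: 2,2,6,6-tetramethylpiperidine, n-BuLi, THF, −78 °C; then 33, −78 °C
Reagents that add atoms: none
Why: α-Vinyl lithiation of the β-alkoxy enone and acylation of the vinyllithium by the aroyl chloride; C3–H is the only acidic proton (C1 and C5 are quaternary, C9 cannot enolise), and this is the known way to acylate C3 of such bicyclic vinylogous esters.

Step 25
Reactants: 35 aroylated silyl ether
Product: 36 (1R,5R,7R)-3-(3,4-dihydroxybenzoyl)-5-[(2E,4S)-4-hydroxy-3,7-dimethylocta-2,6-dien-1-yl]-2-methoxy-8,8-dimethyl-1,7-bis(3-methylbut-2-en-1-yl)bicyclo[3.3.1]non-2-ene-4,9-dione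
Conditions: Bu4NF, AcOH (1:1), THF, 0 °C
Reagents that add atoms: none
Why: Buffered fluoride desilylation removes the two aryl silyl ethers and the secondary silyl ether without base-sensitive side reactions.

Step 26
Reactants: 36 methyl enol ether
Product: 38 target CNP0142498.1, via lithium enolate 37 (not isolated)
Conditions: LiCl, DMSO, 120 °C, argon; then aq. HCl to pH 3
Reagents that add atoms: none
Why: Krapcho-type demethylation of the doubly activated vinylogous ester by chloride gives the enolate of the β-triketone, which is protonated on work-up to the target (enol tautomers in equilibrium).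

**Compound list**

1 | 2-iodoethanol | OCCI | starting material
2 | (2-iodoethoxy)triisopropylsilane | CC(C)[Si](OCCI)(C(C)C)C(C)C | intermediate
3 | methyl 2,6-dimethoxybenzoate | COC(=O)c1c(OC)cccc1OC | starting material
4 | lithium ester enolate of methyl 2,6-dimethoxycyclohexa-2,5-diene-1-carboxylate (not isolated) | COC(O[Li])=C1C(OC)=CCC=C1OC | intermediate
5 | methyl 2,6-dimethoxy-1-[2-(triisopropylsilyloxy)ethyl]cyclohexa-2,5-diene-1-carboxylate | COC(=O)C1(CCO[Si](C(C)C)(C(C)C)C(C)C)C(OC)=CCC=C1OC | intermediate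
6 | 1-{2,6-dimethoxy-1-[2-(triisopropylsilyloxy)ethyl]cyclohexa-2,5-dien-1-yl}ethan-1-one (not isolated) | CC(=O)C1(CCO[Si](C(C)C)(C(C)C)C(C)C)C(OC)=CCC=C1OC | intermediate
7 | lithium 2-{2,6-dimethoxy-1-[2-(triisopropylsilyloxy)ethyl]cyclohexa-2,5-dien-1-yl}propan-2-olate (not isolated) | [Li]OC(C)(C)C1(CCO[Si](C(C)C)(C(C)C)C(C)C)C(OC)=CCC=C1OC | intermediate
8 | 1,5-dimethoxy-6-[2-(triethylsilyloxy)propan-2-yl]-6-[2-(triisopropylsilyloxy)ethyl]cyclohexa-1,4-diene | CC[Si](CC)(CC)OC(C)(C)C1(CCO[Si](C(C)C)(C(C)C)C(C)C)C(OC)=CCC=C1OC | intermediate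
9 | 3,5-dimethoxy-4-[2-(triethylsilyloxy)propan-2-yl]-4-[2-(triisopropylsilyloxy)ethyl]cyclohexa-2,5-dien-1-one | CC[Si](CC)(CC)OC(C)(C)C1(CCO[Si](C(C)C)(C(C)C)C(C)C)C(OC)=CC(=O)C=C1OC | intermediate
10 | lithium vinylogous carboxylate of 11 (not isolated) | [Li]OC1=CC(=O)C=C(OC)C1(CCO[Si](C(C)C)(C(C)C)C(C)C)C(C)(C)O[Si](CC)(CC)CC | intermediate
11 | racemic 3-hydroxy-5-methoxy-4-[2-(triethylsilyloxy)propan-2-yl]-4-[2-(triisopropylsilyloxy)ethyl]cyclohexa-2,5-dien-1-one | OC1=CC(=O)C=C(OC)C1(CCO[Si](C(C)C)(C(C)C)C(C)C)C(C)(C)O[Si](CC)(CC)CC | intermediate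
12 | (S)-3-hydroxy-5-methoxy-4-[2-(triethylsilyloxy)propan-2-yl]-4-[2-(triisopropylsilyloxy)ethyl]cyclohexa-2,5-dien-1-one (quaternary carbon = C1) | OC1=CC(=O)C=C(OC)[C@@]1(CCO[Si](C(C)C)(C(C)C)C(C)C)C(C)(C)O[Si](CC)(CC)CC | intermediate
13 | (S)-2-allyl-3-hydroxy-5-methoxy-4-[2-(triethylsilyloxy)propan-2-yl]-4-[2-(triisopropylsilyloxy)ethyl]cyclohexa-2,5-dien-1-one (allyl on C5) | C=CCC1=C(O)[C@@](CCO[Si](C(C)C)(C(C)C)C(C)C)(C(OC)=CC1=O)C(C)(C)O[Si](CC)(CC)CC | intermediate
14 | bromoacetyl bromide | BrCC(Br)=O | starting material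
15 | ethanethiol | CCS | starting material
16 | S-ethyl 2-bromoethanethioate | CCSC(=O)CBr | intermediate
17 | S-ethyl 2-{(1R,3S)-1-allyl-4-methoxy-2,6-dioxo-3-[2-(triethylsilyloxy)propan-2-yl]-3-[2-(triisopropylsilyloxy)ethyl]cyclohex-4-en-1-yl}ethanethioate (C1 S, C5 R; allyl cis to the silyloxypropyl group) | C=CC[C@]1(CC(=O)SCC)C(=O)[C@@](CCO[Si](C(C)C)(C(C)C)C(C)C)(C(OC)=CC1=O)C(C)(C)O[Si](CC)(CC)CC | intermediate
18 | S-ethyl 2-{(1R,3S)-4-methoxy-2,6-dioxo-1-[(E)-4-oxobut-2-en-1-yl]-3-[2-(triethylsilyloxy)propan-2-yl]-3-[2-(triisopropylsilyloxy)ethyl]cyclohex-4-en-1-yl}ethanethioate | O=C/C=C/C[C@]1(CC(=O)SCC)C(=O)[C@@](CCO[Si](C(C)C)(C(C)C)C(C)C)(C(OC)=CC1=O)C(C)(C)O[Si](CC)(CC)CC | intermediate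
19 | S-ethyl 2-{(1R,3R)-3-(2-hydroxypropan-2-yl)-4-methoxy-2,6-dioxo-1-[(E)-4-oxobut-2-en-1-yl]-3-[2-(triisopropylsilyloxy)ethyl]cyclohex-4-en-1-yl}ethanethioate | O=C/C=C/C[C@]1(CC(=O)SCC)C(=O)[C@@](CCO[Si](C(C)C)(C(C)C)C(C)C)(C(OC)=CC1=O)C(C)(C)O | intermediate
20 | S-ethyl 2-{(1R,3R)-4-methoxy-2,6-dioxo-1-[(E)-4-oxobut-2-en-1-yl]-3-(prop-1-en-2-yl)-3-[2-(triisopropylsilyloxy)ethyl]cyclohex-4-en-1-yl}ethanethioate (C1 R, C5 R; key-step precursor) | O=C/C=C/C[C@]1(CC(=O)SCC)C(=O)[C@@](CCO[Si](C(C)C)(C(C)C)C(C)C)(C(OC)=CC1=O)C(C)=C | intermediate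
21 | S-ethyl 2-{(1R,5R,7S)-2-methoxy-8,8-dimethyl-4,9-dioxo-7-(2-oxoethyl)-1-[2-(triisopropylsilyloxy)ethyl]bicyclo[3.3.1]non-2-en-5-yl}ethanethioate (key-step product, 7-exo) | O=CC[C@@H]1C[C@]2(CC(=O)SCC)C(=O)[C@@](CCO[Si](C(C)C)(C(C)C)C(C)C)(C(OC)=CC2=O)C1(C)C | intermediate
22 | S-ethyl 2-[(1R,5R,7S)-1-(2-hydroxyethyl)-2-methoxy-8,8-dimethyl-4,9-dioxo-7-(2-oxoethyl)bicyclo[3.3.1]non-2-en-5-yl]ethanethioate | O=CC[C@@H]1C[C@]2(CC(=O)SCC)C(=O)[C@@](CCO)(C(OC)=CC2=O)C1(C)C | intermediate
23 | S-ethyl 2-[(1R,5R,7S)-2-methoxy-8,8-dimethyl-4,9-dioxo-1,7-bis(2-oxoethyl)bicyclo[3.3.1]non-2-en-5-yl]ethanethioate | O=CC[C@@H]1C[C@]2(CC(=O)SCC)C(=O)[C@@](CC=O)(C(OC)=CC2=O)C1(C)C | intermediate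
24 | S-ethyl 2-[(1R,5R,7R)-2-methoxy-8,8-dimethyl-1,7-bis(3-methylbut-2-en-1-yl)-4,9-dioxobicyclo[3.3.1]non-2-en-5-yl]ethanethioate | CC(C)=CC[C@@H]1C[C@]2(CC(=O)SCC)C(=O)[C@@](CC=C(C)C)(C(OC)=CC2=O)C1(C)C | intermediate
25 | 2-[(1R,5R,7R)-2-methoxy-8,8-dimethyl-1,7-bis(3-methylbut-2-en-1-yl)-4,9-dioxobicyclo[3.3.1]non-2-en-5-yl]acetaldehyde | CC(C)=CC[C@@H]1C[C@]2(CC=O)C(=O)[C@@](CC=C(C)C)(C(OC)=CC2=O)C1(C)C | intermediate
26 | (E)-4-[(1R,5S,7R)-2-methoxy-8,8-dimethyl-1,7-bis(3-methylbut-2-en-1-yl)-4,9-dioxobicyclo[3.3.1]non-2-en-5-yl]-2-methylbut-2-enal | CC(C)=CC[C@@H]1C[C@]2(C/C=C(\C)C=O)C(=O)[C@@](CC=C(C)C)(C(OC)=CC2=O)C1(C)C | intermediate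
27 | diisopinocampheylborinate ester of 28 (not isolated) | CC(C)=CC[C@@H]1C[C@]2(C/C=C(\C)[C@@H](OB([C@@H]3C[C@@H]4C[C@H]([C@H]3C)C4(C)C)[C@@H]3C[C@@H]4C[C@H]([C@H]3C)C4(C)C)CC=C)C(=O)[C@@](CC=C(C)C)(C(OC)=CC2=O)C1(C)C | intermediate
28 | (1R,5S,7R)-5-[(2E,4S)-4-hydroxy-3-methylhepta-2,6-dien-1-yl]-2-methoxy-8,8-dimethyl-1,7-bis(3-methylbut-2-en-1-yl)bicyclo[3.3.1]non-2-ene-4,9-dione | CC(C)=CC[C@@H]1C[C@]2(C/C=C(\C)[C@@H](O)CC=C)C(=O)[C@@](CC=C(C)C)(C(OC)=CC2=O)C1(C)C | intermediate
29 | (1R,5S,7R)-5-[(2E,4S)-4-hydroxy-3,7-dimethylocta-2,6-dien-1-yl]-2-methoxy-8,8-dimethyl-1,7-bis(3-methylbut-2-en-1-yl)bicyclo[3.3.1]non-2-ene-4,9-dione | CC(C)=CC[C@@H]1C[C@]2(C/C=C(\C)[C@@H](O)CC=C(C)C)C(=O)[C@@](CC=C(C)C)(C(OC)=CC2=O)C1(C)C | intermediate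
30 | (1R,5S,7R)-5-[(2E,4S)-3,7-dimethyl-4-(triethylsilyloxy)octa-2,6-dien-1-yl]-2-methoxy-8,8-dimethyl-1,7-bis(3-methylbut-2-en-1-yl)bicyclo[3.3.1]non-2-ene-4,9-dione | CC(C)=CC[C@@H]1C[C@]2(C/C=C(\C)[C@@H](O[Si](CC)(CC)CC)CC=C(C)C)C(=O)[C@@](CC=C(C)C)(C(OC)=CC2=O)C1(C)C | intermediate
31 | 3,4-dihydroxybenzoic acid | OC(=O)c1ccc(O)c(O)c1 | starting material
32 | tert-butyldimethylsilyl 3,4-bis(tert-butyldimethylsilyloxy)benzoate | CC(C)(C)[Si](C)(C)OC(=O)c1ccc(O[Si](C)(C)C(C)(C)C)c(O[Si](C)(C)C(C)(C)C)c1 | intermediate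
33 | 3,4-bis(tert-butyldimethylsilyloxy)benzoyl chloride | ClC(=O)c1ccc(O[Si](C)(C)C(C)(C)C)c(O[Si](C)(C)C(C)(C)C)c1 | intermediate
34 | C3 vinyllithium of 30 (not isolated) | CC(C)=CC[C@@H]1C[C@]2(C/C=C(\C)[C@@H](O[Si](CC)(CC)CC)CC=C(C)C)C(=O)[C@@](CC=C(C)C)(C(OC)=C([Li])C2=O)C1(C)C | intermediate
35 | (1R,5R,7R)-3-[3,4-bis(tert-butyldimethylsilyloxy)benzoyl]-5-[(2E,4S)-3,7-dimethyl-4-(triethylsilyloxy)octa-2,6-dien-1-yl]-2-methoxy-8,8-dimethyl-1,7-bis(3-methylbut-2-en-1-yl)bicyclo[3.3.1]non-2-ene-4,9-dione | CC(C)=CC[C@@H]1C[C@]2(C/C=C(\C)[C@@H](O[Si](CC)(CC)CC)CC=C(C)C)C(=O)[C@@](CC=C(C)C)(C(OC)=C(C(=O)c3ccc(O[Si](C)(C)C(C)(C)C)c(O[Si](C)(C)C(C)(C)C)c3)C2=O)C1(C)C | intermediate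
36 | (1R,5R,7R)-3-(3,4-dihydroxybenzoyl)-5-[(2E,4S)-4-hydroxy-3,7-dimethylocta-2,6-dien-1-yl]-2-methoxy-8,8-dimethyl-1,7-bis(3-methylbut-2-en-1-yl)bicyclo[3.3.1]non-2-ene-4,9-dione | CC(C)=CC[C@@H]1C[C@]2(C/C=C(\C)[C@@H](O)CC=C(C)C)C(=O)[C@@](CC=C(C)C)(C(OC)=C(C(=O)c3ccc(O)c(O)c3)C2=O)C1(C)C | intermediate
37 | lithium enolate of 38 (not isolated) | CC(C)=CC[C@@H]1C[C@]2(C/C=C(\C)[C@@H](O)CC=C(C)C)C(=O)[C@@](CC=C(C)C)(C(O[Li])=C(C(=O)c3ccc(O)c(O)c3)C2=O)C1(C)C | intermediate
38 | (1S,5S,7R)-3-(3,4-dihydroxybenzoyl)-4-hydroxy-5-[(2E,4S)-4-hydroxy-3,7-dimethylocta-2,6-dien-1-yl]-8,8-dimethyl-1,7-bis(3-methylbut-2-en-1-yl)bicyclo[3.3.1]non-3-ene-2,9-dione (CNP0142498.1) | CC(C)=CC[C@@H]1C[C@]2(C/C=C(\C)[C@@H](O)CC=C(C)C)C(=O)[C@@](CC=C(C)C)(C(=O)C(C(=O)c3ccc(O)c(O)c3)=C2O)C1(C)C | target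

**Step count and risks**

Total step count: 26. Longest linear sequence: 23 steps (steps 1–7, 9–21, 24–26).

Steps most likely to fail:

1. Step 13. The tertiary β-keto radical may be reduced (net hydrogenation of the isopropenyl group) or undergo 1,2-acyl shift before it cyclises, and the metal hydride may reduce the enal. Fallback: it sets out from tertiary alcohol 19 (step 12 is skipped) and comes back at 21. Acylation of 19 with methyl chlorooxoacetate (Et3N, DMAP, CH2Cl2) would give the tert-alkyl methyl oxalate F1. Hydrolysis with one equivalent of aqueous CsOH in THF would give the cesium tert-alkyl oxalate F2. Irradiation with blue light in the presence of Ir[dF(CF3)ppy]2(dtbbpy)PF6 in DME/DMF/H2O would release the same C8 radical by double decarboxylation, with no metal hydride present; 6-exo addition to the enal, reduction of the α-formyl radical by the photocatalyst and protonation would give 21.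

2. Step 9. The hindered enolate may be alkylated on oxygen, or facial selectivity may be insufficient. Fallback: it sets out from 13 and comes back at 17. Conjugate addition of 13 to nitroethylene (cat. Et3N, THF, −20 °C), which is inherently C-selective and has the same facial bias, would give the 2-nitroethyl compound F3. Oxidative Nef-type conversion of the primary nitro group with NaNO2/AcOH in DMSO would give the carboxylic acid F4. Steglich thioesterification with EtSH (carbodiimide, DMAP) would give 17.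

3. Step 16. Acyl transfer from the thioester to the basic ylide, or enolisation of the aldehydes, may consume material. Fallback: it sets out from 23 and comes back at 24. A Julia–Kocienski olefination with 5-(isopropylsulfonyl)-1-phenyl-1H-tetrazole and KHMDS (DME, −60 °C), whose hindered sulfonyl carbanion is a much poorer acyl acceptor, would convert both aldehydes into prenyl groups; no new compound lies on the way.

**Further compounds**

F1 | step 13 | methyl oxalate ester of tertiary alcohol 19 (methyl 2-[ring A C1]-propan-2-yl oxalate) | O=C/C=C/C[C@]1(CC(=O)SCC)C(=O)[C@@](CCO[Si](C(C)C)(C(C)C)C(C)C)(C(OC)=CC1=O)C(C)(C)OC(=O)C(=O)OC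
F2 | step 13 | cesium oxalate half-ester of tertiary alcohol 19 | O=C/C=C/C[C@]1(CC(=O)SCC)C(=O)[C@@](CCO[Si](C(C)C)(C(C)C)C(C)C)(C(OC)=CC1=O)C(C)(C)OC(=O)C(=O)[O-].[Cs+]
F3 | step 9 | C5-allyl C5-(2-nitroethyl) ring A dione (C1 S; nitroethyl trans to the silyloxypropyl group) | C=CC[C@]1(CC[N+](=O)[O-])C(=O)[C@@](CCO[Si](C(C)C)(C(C)C)C(C)C)(C(OC)=CC1=O)C(C)(C)O[Si](CC)(CC)CC
F4 | step 9 | C5-allyl C5-(carboxymethyl) ring A dione (acid corresponding to thioester 17) | C=CC[C@]1(CC(=O)O)C(=O)[C@@](CCO[Si](C(C)C)(C(C)C)C(C)C)(C(OC)=CC1=O)C(C)(C)O[Si](CC)(CC)CC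
F0 | step 16 | none | none
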